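**Assumption:** CNP0152986.1 is taken to be exactly the given SMILES, i.e. (5S,8R,9R,10S,13R)-8α,15-epoxylabdan-16-yl acetate. Labdane numbering is used for atom labels: decalin C1–C10; C8 carries O and Me-17; chain C9–C11–C12–C13(–C16)–C14–C15–O.

**Abbreviations:** Fmppy = cyclometalated 2-(4-fluorophenyl)-4-methylpyridine; dtbbpy = 4,4'-di-tert-butyl-2,2'-bipyridine; cod = 1,5-cyclooctadiene.

## Retrosynthetic overview

- Target ⇒ acetylation and C16 aldehyde reduction ⇒ the 13R oxocane aldehyde.
- Key disconnection C13–C14 (ring-closing, last C–C bond): the α-carbon of a C16 aldehyde, made electrophilic as its enamine radical cation (enolonium-type polarity reversal), is joined to the nucleophilic terminus of an O-vinyl ether on C8–O. Both carbons are normally nucleophilic. The bond creates the 1,4-dioxygen pattern O–C16–C13–C14–C15–O, the eight-membered ring and the C13 stereocentre in one step.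
- Cyclization precursor ⇒ O-vinylation of C8–OH (brings C14, C15) and a four-carbon aldehyde chain C11–C12–C13–C16 from Wittig homologation of the sclareolide lactol.
- Rings A and B with C5, C8, C9, C10 are bought as (+)-sclareolide. Ring order: decalin (purchased), then the oxocane (ring C) in the key step.

## Route

Step 1
Reactants: 1 (+)-sclareolide
Product: 2 sclareolide lactol (C12 anomers)
Conditions: i-Bu2AlH (1.1 equiv), CH2Cl2, −78 °C; aq. KNaC4H4O6
Reagents that add atoms: none
Why: Partial lactone reduction with i-Bu2AlH at −78 °C stops at the tetrahedral aluminate, which gives the lactol on work-up; C5, C8, C9 and C10 are untouched and the new C12 centre is an irrelevant anomeric mixture.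

Step 2
Reactants: 2 sclareolide lactol; 3 ethyl (triphenylphosphoranylidene)acetate
Product: 4 ethyl (E)-4-[(1R,2R,4aS,8aS)-2-hydroxy-2,5,5,8a-tetramethyldecahydronaphthalen-1-yl]but-2-enoate
Conditions: 3 (1.5 equiv), PhCO2H (10 mol%), toluene, 80 °C
Reagents that add atoms: ethyl (triphenylphosphoranylidene)acetate, CCOC(=O)C=P(c1ccccc1)(c1ccccc1)c1ccccc1
Why: Wittig olefination of the open hydroxy-aldehyde form of the lactol with a stabilized ylide gives the E-enoate, the acid co-catalyst speeding ring opening and keeping the medium non-basic so that the C8–OH does not add back by oxa-Michael reaction; no stereocentre is formed.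

Step 3
Reactants: 4 ethyl (E)-4-[(1R,2R,4aS,8aS)-2-hydroxy-2,5,5,8a-tetramethyldecahydronaphthalen-1-yl]but-2-enoate
Product: 5 ethyl 4-[(1R,2R,4aS,8aS)-2-hydroxy-2,5,5,8a-tetramethyldecahydronaphthalen-1-yl]butanoate
Conditions: H2 (1 atm), 10% Pd/C, EtOAc, rt
Reagents that add atoms: none
Why: Heterogeneous catalytic hydrogenation saturates the conjugated C12=C13 bond without touching the ester or the tertiary alcohol and removes the oxa-Michael liability; no stereocentre is formed.

Step 4
Reactants: 5 ethyl 4-[(1R,2R,4aS,8aS)-2-hydroxy-2,5,5,8a-tetramethyldecahydronaphthalen-1-yl]butanoate; 6 vinyl acetate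
Product: 7 ethyl 4-[(1R,2R,4aS,8aS)-2-(ethenyloxy)-2,5,5,8a-tetramethyldecahydronaphthalen-1-yl]butanoate
Conditions: [Ir(cod)Cl]2 (2 mol%), Na2CO3 (0.6 equiv), 6 (5 equiv), toluene, 100 °C
Reagents that add atoms: vinyl acetate, C=COC(C)=O
Why: Iridium-catalysed transfer vinylation (addition of the iridium alkoxide to vinyl acetate, then β-acetate elimination) tolerates tertiary alcohols and runs under weakly basic conditions that leave the ethyl ester alone; C8 is not a reacting centre, so its configuration is retained.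

Step 5
Reactants: 7 ethyl 4-[(1R,2R,4aS,8aS)-2-(ethenyloxy)-2,5,5,8a-tetramethyldecahydronaphthalen-1-yl]butanoate
Product: 8 4-[(1R,2R,4aS,8aS)-2-(ethenyloxy)-2,5,5,8a-tetramethyldecahydronaphthalen-1-yl]butanal
Conditions: i-Bu2AlH (1.05 equiv), toluene, −78 °C; MeOH, then aq. KNaC4H4O6
Reagents that add atoms: none
Why: Partial ester reduction with i-Bu2AlH at −78 °C gives the aldehyde when the aluminate collapses on neutral tartrate work-up, which also keeps the acid-labile vinyl ether intact; no stereocentre is affected.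

Step 6
Reactants: 8 4-[(1R,2R,4aS,8aS)-2-(ethenyloxy)-2,5,5,8a-tetramethyldecahydronaphthalen-1-yl]butanal
Product: 11 (13R)-8α,15-epoxylabdan-16-ol, via catalyst enamine 9 (not isolated), via oxocane aldehyde 10 (not isolated)
Conditions: (2S,5S)-5-benzyl-2-tert-butyl-3-methylimidazolidin-4-one·CF3CO2H (20 mol%), [Ir(Fmppy)2(dtbbpy)]PF6 (1 mol%), 2,4,6-triisopropylbenzenethiol (10 mol%), DME, H2O (2 equiv), 0.01 M, blue LEDs, −40 °C; then NaBH4, MeOH, −40 → 0 °C
Reagents that add atoms: none
Why: Proposed new method: an 8-endo ring closure by photoredox/enamine/thiol triple catalysis, in which the aldehyde condenses with the imidazolidinone to E-enamine 9, the photoexcited trivalent iridium complex oxidizes 9 to the electrophilic three-π-electron enamine radical cation (an enolonium-type, reversed-polarity form of the normally nucleophilic α-carbon C13), this adds to the nucleophilic terminal carbon C14 of the tethered vinyl ether (the only regiochemistry that gives the oxygen-stabilized C15 radical, so 7-exo closure does not compete), the thiol gives a hydrogen atom to C15 and hydrolysis releases aldehyde 10 and the amine; the closest known reaction type is the intramolecular enantioselective α-alkylation of aldehydes with tethered olefins under the same triple catalysis (five- to seven-membered rings), supported by 8-endo cyclizations of electrophilic α-carbonyl radicals; C13 is set by the catalyst, whose benzyl group blocks the Re face of the enamine so that C14 bonds to the Si face and gives 13R, and NaBH4 then reduces the epimerizable aldehyde in the same flask.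

Step 7
Reactants: 11 (13R)-8α,15-epoxylabdan-16-ol; 12 acetic anhydride
Product: 13 (13R)-8α,15-epoxylabdan-16-yl acetate (CNP0152986.1)
Conditions: 12 (1.5 equiv), pyridine, DMAP (5 mol%), CH2Cl2, rt
Reagents that add atoms: acetic anhydride, CC(=O)OC(C)=O
Why: DMAP-catalysed acylation of the unhindered primary alcohol gives the acetate without touching any stereocentre, and the product is the target.

## Compound list

1 | (+)-sclareolide, (3aR,5aS,9aS,9bR)-3a,6,6,9a-tetramethyldecahydronaphtho[2,1-b]furan-2(1H)-one | O=C1O[C@]2(C)CC[C@H]3C(C)(C)CCC[C@]3(C)[C@H]2C1 | starting material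
2 | sclareolide lactol, (3aR,5aS,9aS,9bR)-3a,6,6,9a-tetramethyldodecahydronaphtho[2,1-b]furan-2-ol (C12 anomers) | OC1O[C@]2(C)CC[C@H]3C(C)(C)CCC[C@]3(C)[C@H]2C1 | intermediate
3 | ethyl (triphenylphosphoranylidene)acetate | CCOC(=O)C=P(c1ccccc1)(c1ccccc1)c1ccccc1 | starting material
4 | ethyl (E)-4-[(1R,2R,4aS,8aS)-2-hydroxy-2,5,5,8a-tetramethyldecahydronaphthalen-1-yl]but-2-enoate | O[C@]1(C)CC[C@H]2C(C)(C)CCC[C@]2(C)[C@H]1C/C=C/C(=O)OCC | intermediate
5 | ethyl 4-[(1R,2R,4aS,8aS)-2-hydroxy-2,5,5,8a-tetramethyldecahydronaphthalen-1-yl]butanoate | O[C@]1(C)CC[C@H]2C(C)(C)CCC[C@]2(C)[C@H]1CCCC(=O)OCC | intermediate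
6 | vinyl acetate | C=COC(C)=O | starting material
7 | ethyl 4-[(1R,2R,4aS,8aS)-2-(ethenyloxy)-2,5,5,8a-tetramethyldecahydronaphthalen-1-yl]butanoate | C=CO[C@]1(C)CC[C@H]2C(C)(C)CCC[C@]2(C)[C@H]1CCCC(=O)OCC | intermediate
8 | 4-[(1R,2R,4aS,8aS)-2-(ethenyloxy)-2,5,5,8a-tetramethyldecahydronaphthalen-1-yl]butanal | C=CO[C@]1(C)CC[C@H]2C(C)(C)CCC[C@]2(C)[C@H]1CCCC=O | intermediate
9 | (E)-enamine of 8 with (2S,5S)-5-benzyl-2-tert-butyl-3-methylimidazolidin-4-one (catalyst N1 on C16, double bond C13=C16) | C=CO[C@]1(C)CC[C@H]2C(C)(C)CCC[C@]2(C)[C@H]1CC/C=C/N3[C@H](C(C)(C)C)N(C)C(=O)[C@@H]3Cc4ccccc4 | intermediate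
10 | (13R)-8α,15-epoxylabdan-16-al (5S,8R,9R,10S,13R; oxocane O–C15–C14–C13–C12–C11–C9–C8 trans-fused to ring B, CHO on C13) | O=C[C@H]1CCO[C@]2(C)CC[C@H]3C(C)(C)CCC[C@]3(C)[C@H]2CC1 | intermediate
11 | (13R)-8α,15-epoxylabdan-16-ol (5S,8R,9R,10S,13R) | OC[C@H]1CCO[C@]2(C)CC[C@H]3C(C)(C)CCC[C@]3(C)[C@H]2CC1 | intermediate
12 | acetic anhydride | CC(=O)OC(C)=O | starting material
13 | (13R)-8α,15-epoxylabdan-16-yl acetate (5S,8R,9R,10S,13R), CNP0152986.1 | CC(=O)OC[C@H]1CCO[C@]2(C)CC[C@H]3C(C)(C)CCC[C@]3(C)[C@H]2CC1 | target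

## Step count and risks

Total steps: 7. Longest linear sequence: 7 (fully linear from 1).

**Most likely to fail, in order:**

**Step 6 (key ring closure).** Risks: the 8-endo closure may be too slow for the short-lived radical cation; the thiol may be consumed by thiol-ene addition to the vinyl ether; the amine salt may hydrolyse the vinyl ether; the decalin may oppose the catalyst's facial preference at C13.
Fallback, from 7 back to 11: close the ring with a tin-hydride radical chain on an α-bromo ester instead of enamine catalysis. Ester 7 is deprotonated with LiN(i-Pr)2 (THF, −78 °C) and brominated with CBr4 to give ethyl 2-bromo-4-[(1R,2R,4aS,8aS)-2-(ethenyloxy)-2,5,5,8a-tetramethyldecahydronaphthalen-1-yl]butanoate F1 (C13 epimers). Slow addition of n-Bu3SnH with AIBN (benzene, 80 °C, 3 mM) generates the electrophilic α-ester radical at C13, which closes 8-endo onto the vinyl ether terminus. This gives ethyl (13R)-8α,15-epoxylabdan-16-oate F2 together with its 13S epimer. The epimers are separated and the 13S ester is recycled by NaOEt equilibration. LiAlH4 (THF, 0 °C) then reduces F2 to alcohol 11.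

**Step 4 (O-vinylation of the hindered tertiary C8–OH).** Risks: slow alkoxide exchange at iridium; competing lactonization of 5.
Fallback, from 5 back to 7: acetal formation and elimination instead of transfer vinylation. Alcohol 5 with ethyl vinyl ether and PPTS (CH2Cl2, rt) gives the mixed acetal ethyl 4-[(1R,2R,4aS,8aS)-2-(1-ethoxyethoxy)-2,5,5,8a-tetramethyldecahydronaphthalen-1-yl]butanoate F3. Me3SiOTf and Et3N (CH2Cl2, 0 °C) then ionize the less hindered ethoxy group and deprotonate the oxocarbenium ion to give vinyl ether 7.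

**Step 2 (Wittig on the lactol).** Risks: slow reaction of the hindered lactol; oxa-Michael closure of 4 to a tetrahydrofuran on prolonged heating.
Fallback, from 2 back to 5: olefin metathesis instead of a stabilized-ylide Wittig. Lactol 2 with Ph3P=CH2 (from Ph3PCH3Br and KOt-Bu, THF, rt) gives (1R,2R,4aS,8aS)-2,5,5,8a-tetramethyl-1-(prop-2-en-1-yl)decahydronaphthalen-2-ol F4. Cross-metathesis of F4 with ethyl acrylate (second-generation Hoveyda–Grubbs catalyst, CH2Cl2, 40 °C) forms enoate 4, which is hydrogenated in the same vessel by the ruthenium residue under H2 (10 bar, 60 °C) to give 5 without isolating 4.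

## Further compounds

F1 | step 6 | ethyl 2-bromo-4-[(1R,2R,4aS,8aS)-2-(ethenyloxy)-2,5,5,8a-tetramethyldecahydronaphthalen-1-yl]butanoate (C13 epimers) | C=CO[C@]1(C)CC[C@H]2C(C)(C)CCC[C@]2(C)[C@H]1CCC(Br)C(=O)OCC
F2 | step 6 | ethyl (13R)-8α,15-epoxylabdan-16-oate | CCOC(=O)[C@H]1CCO[C@]2(C)CC[C@H]3C(C)(C)CCC[C@]3(C)[C@H]2CC1
F3 | step 4 | ethyl 4-[(1R,2R,4aS,8aS)-2-(1-ethoxyethoxy)-2,5,5,8a-tetramethyldecahydronaphthalen-1-yl]butanoate (acetal epimers) | CCOC(C)O[C@]1(C)CC[C@H]2C(C)(C)CCC[C@]2(C)[C@H]1CCCC(=O)OCC
F4 | step 2 | (1R,2R,4aS,8aS)-2,5,5,8a-tetramethyl-1-(prop-2-en-1-yl)decahydronaphthalen-2-ol | O[C@]1(C)CC[C@H]2C(C)(C)CCC[C@]2(C)[C@H]1CC=C
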